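**Retrosynthetic overview**

1. The target is an achiral cyclobutane: ring carbons C1 and C3 each carry a 2,4-dihydroxybenzoyl group, C2 and C4 each carry a phenyl group, and every vicinal pair is trans. The two exocyclic carbonyl carbons therefore stand 1,3 and cis, and C1 and C3 are epimerisable.
2. The strategy rests on that feature: if the two carbonyl carbons are bonded to each other as a glycol, the cyclobutane becomes the four-membered ring of a bicyclo[2.1.1]hexane (glycol carbons as the two-carbon bridge, phenyl-bearing carbons as the two one-carbon bridges), which a 1,5-diene closes in one crossed [2+2] photocycloaddition.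
3. Disconnections, backwards: the aryl–carbonyl bonds (aryllithium on a cyclobutane dialdehyde, then oxidation); epimerisation at C1 and C3; cleavage of the glycol C–C bond; the two opposite cyclobutane bonds C1–C4 and C2–C3 (photocycloaddition of 1,6-diphenylhexa-1,5-diene-3,4-diol); the carbinol–carbinol bond (pinacol homocoupling of two molecules of cinnamaldehyde).
4. Ring order: in the photochemical step the cyclopentane closes first and the cyclobutane second; glycol cleavage then opens the five-membered ring and leaves the cyclobutane.
5. The threo (C2-symmetric) glycol is used, not the meso one: titanium-mediated pinacol coupling gives it directly, and in the photoadduct it places one hydroxyl beside each phenyl group, whereas the meso glycol would put both hydroxyls beside the same phenyl and push it to the wrong side.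

Key step: step 2

Remark: the target has two mirror planes and is achiral; the dienediol and the bicyclic glycol are racemic and one enantiomer is drawn throughout.

**Step 1**
Reactants: 1 (E)-cinnamaldehyde (two molecules are joined)
Product: 2 (3S*,4S*)-(1E,5E)-1,6-diphenylhexa-1,5-diene-3,4-diol (threo, racemic)
Conditions: Cp2TiCl2 (2.2 equiv), Zn dust (2 equiv), THF, rt; then 1 (2 equiv), −78 °C → rt; 1 M HCl; recrystallisation
Reagents that add atoms: (E)-cinnamaldehyde (second molecule of 1), O=C/C=C/c1ccccc1
Why: Pinacol homocoupling by Cp2TiCl (trivalent titanium): two molecules of 1 are reduced to titanium-bound ketyl radicals that join at their carbonyl carbons, and the anti arrangement of the two bulky titanium-bearing oxygens in the coupling transition state should set the two new carbinol centres in the threo relation, the minor meso diol being removed by recrystallisation.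

**Step 2**
Reactants: 2 (3S*,4S*)-(1E,5E)-1,6-diphenylhexa-1,5-diene-3,4-diol
Product: 3 trans-5,6-diphenylbicyclo[2.1.1]hexane-2,3-diol (racemic, C2-symmetric, hydroxyls trans; each phenyl points toward the glycol bridge, so the two phenyls are cis on the cyclobutane)
Conditions: thioxanthone (10 mol%), degassed MeCN (0.01 M), 395 nm LED, rt
Reagents that add atoms: none
Why: Triplet energy transfer from thioxanthone to one styrene gives a twisted 1,2-biradical; its benzylic carbon adds to the inner carbon of the other styrene, and the triplet 1,4-biradical so formed (one secondary ring radical, one exocyclic benzylic radical) closes after intersystem crossing. The closest known reaction type is the sensitised intramolecular crossed [2+2] photocycloaddition of styrene-containing 1,5-dienes to bicyclo[2.1.1]hexanes (rule of five). The five-membered ring closes by 5-exo-trig radical addition and the four-membered ring by 1,4-biradical recombination, which together make the two opposite cyclobutane bonds. The two bridgehead centres follow from the bicyclic framework and the fixed carbinol centres, because the two-carbon tether can only span one face of the new cyclobutane; the first phenyl-bearing centre is set in the 5-exo closure, where phenyl and the styryl-derived carbon should take the trans relation on the forming cyclopentane, and the second in the recombination, where the aryl group should avoid the cleft between the two one-carbon bridges. The step needs crossed over straight closure, which the two-carbon tether secures because a straight adduct would have to begin with a 4-exo closure, and it needs both phenyl groups beside the glycol bridge (hence cis to each other), which the threo glycol supports by putting a single small hydroxyl next to each phenyl while the inner positions of the two one-carbon bridges lie only about 2 Å apart and cannot both hold an aryl group. Alkene geometry is lost in the triplet, so E/Z isomerisation of 2 under irradiation does no harm.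

**Step 3**
Reactants: 3 trans-5,6-diphenylbicyclo[2.1.1]hexane-2,3-diol
Product: 4 all-cis-2,4-diphenylcyclobutane-1,3-dicarbaldehyde (r-1,c-2,c-3,c-4)
Conditions: Pb(OAc)4 (1.3 equiv), pyridine, rt
Reagents that add atoms: none
Why: Criegee glycol cleavage: lead tetraacetate can cleave a rigid trans-glycol through a non-cyclic lead alkoxide when pyridine assists, opening of the five-membered ring releases part of the strain of the bicycle, and no stereocentre is touched, so the four ring substituents stay all-cis.

**Step 4**
Reactants: 4 all-cis-2,4-diphenylcyclobutane-1,3-dicarbaldehyde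
Product: 5 (1α,2β,3α,4β)-2,4-diphenylcyclobutane-1,3-dicarbaldehyde (r-1,t-2,c-3,t-4; every vicinal pair trans)
Conditions: DBU (0.2 equiv), CH2Cl2, rt (crude 4)
Reagents that add atoms: none
Why: Base-catalysed epimerisation through the enolate of each aldehyde: both formyl-bearing carbons invert under thermodynamic control until each formyl group is trans to its two phenyl neighbours, while the phenyl-bearing carbons cannot epimerise, which sets the final configuration of target carbons C1 and C3.

**Step 5**
Reactants: 6 4-bromobenzene-1,3-diol
Product: 7 1-bromo-2,4-bis(methoxymethoxy)benzene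
Conditions: MOMCl (2.5 equiv), iPr2NEt (3 equiv), CH2Cl2, 0 °C → rt
Reagents that add atoms: chloromethyl methyl ether (MOMCl), COCCl
Why: Williamson-type O-alkylation of both phenols by the reactive α-chloro ether (MOM protection), with no stereocentre involved.

**Step 6**
Reactants: 5 (1α,2β,3α,4β)-2,4-diphenylcyclobutane-1,3-dicarbaldehyde; 7 1-bromo-2,4-bis(methoxymethoxy)benzene
Product: 9 (1α,2β,3α,4β)-1,3-bis{[2,4-bis(methoxymethoxy)phenyl](hydroxy)methyl}-2,4-diphenylcyclobutane (mixture of carbinol epimers), via [2,4-bis(methoxymethoxy)phenyl]lithium 8 (not isolated)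
Conditions: 7 (2.6 equiv), n-BuLi (2.5 equiv), THF, −78 °C; then 5, −78 → 0 °C; H2O
Reagents that add atoms: none
Why: Bromine–lithium exchange gives the ortho-alkoxy-stabilised aryllithium, which undergoes 1,2-addition to both aldehydes at low temperature; the two new carbinol centres form without control and are removed in step 7.

**Step 7**
Reactants: 9 (1α,2β,3α,4β)-1,3-bis{[2,4-bis(methoxymethoxy)phenyl](hydroxy)methyl}-2,4-diphenylcyclobutane
Product: 10 [(1α,2β,3α,4β)-2,4-diphenylcyclobutane-1,3-diyl]bis{[2,4-bis(methoxymethoxy)phenyl]methanone}
Conditions: DMP (2.5 equiv), CH2Cl2, rt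
Reagents that add atoms: none
Why: Dess–Martin oxidation of both benzylic alcohols under near-neutral conditions should converge all carbinol epimers to one diketone and leave the MOM ethers and the ring centres untouched.

**Step 8**
Reactants: 10 [(1α,2β,3α,4β)-2,4-diphenylcyclobutane-1,3-diyl]bis{[2,4-bis(methoxymethoxy)phenyl]methanone}
Product: 11 [(1α,2β,3α,4β)-2,4-diphenylcyclobutane-1,3-diyl]bis[(2,4-dihydroxyphenyl)methanone] (CNP0398987.1)
Conditions: HCl (3 M aq.), MeOH, 50 °C
Reagents that add atoms: none
Why: Acid-catalysed acetal exchange (MOM cleavage) in methanol frees the four phenols, and the ring centres already hold their thermodynamically preferred all-trans arrangement, so acid cannot change them.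

**Compound list**

1 | (E)-cinnamaldehyde | O=C/C=C/c1ccccc1 | starting material
2 | (3S*,4S*)-(1E,5E)-1,6-diphenylhexa-1,5-diene-3,4-diol (threo, racemic) | O[C@@H](/C=C/c1ccccc1)[C@@H](O)/C=C/c1ccccc1 | intermediate
3 | trans-5,6-diphenylbicyclo[2.1.1]hexane-2,3-diol, both phenyls on the side of the glycol bridge (racemic) | O[C@@H]1[C@@H](O)[C@@H]2[C@H](c3ccccc3)[C@H]1[C@@H]2c1ccccc1 | intermediate
4 | all-cis-2,4-diphenylcyclobutane-1,3-dicarbaldehyde | O=C[C@@H]1[C@H](c2ccccc2)[C@H](C=O)[C@@H]1c1ccccc1 | intermediate
5 | (1α,2β,3α,4β)-2,4-diphenylcyclobutane-1,3-dicarbaldehyde | O=C[C@H]1[C@H](c2ccccc2)[C@@H](C=O)[C@@H]1c1ccccc1 | intermediate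
6 | 4-bromobenzene-1,3-diol (4-bromoresorcinol) | Oc1ccc(Br)c(O)c1 | starting material
7 | 1-bromo-2,4-bis(methoxymethoxy)benzene | COCOc1ccc(Br)c(OCOC)c1 | intermediate
8 | [2,4-bis(methoxymethoxy)phenyl]lithium | [Li]c1ccc(OCOC)cc1OCOC | intermediate
9 | (1α,2β,3α,4β)-1,3-bis{[2,4-bis(methoxymethoxy)phenyl](hydroxy)methyl}-2,4-diphenylcyclobutane, carbinol epimers | OC(c1ccc(OCOC)cc1OCOC)[C@H]1[C@H](c2ccccc2)[C@@H](C(O)c2ccc(OCOC)cc2OCOC)[C@@H]1c1ccccc1 | intermediate
10 | [(1α,2β,3α,4β)-2,4-diphenylcyclobutane-1,3-diyl]bis{[2,4-bis(methoxymethoxy)phenyl]methanone} | O=C(c1ccc(OCOC)cc1OCOC)[C@H]1[C@H](c2ccccc2)[C@@H](C(=O)c2ccc(OCOC)cc2OCOC)[C@@H]1c1ccccc1 | intermediate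
11 | [(1α,2β,3α,4β)-2,4-diphenylcyclobutane-1,3-diyl]bis[(2,4-dihydroxyphenyl)methanone] | O=C(c1ccc(O)cc1O)[C@H]1[C@H](c2ccccc2)[C@@H](C(=O)c2ccc(O)cc2O)[C@@H]1c1ccccc1 | target

**Step count**

Total: 8 steps. Longest linear sequence: 7 steps (steps 1, 2, 3, 4, 6, 7, 8 from cinnamaldehyde); step 5 is a one-step branch.

**Steps most likely to fail**

Step 2. Diastereoselection in the two ring closures may be poor, so that one phenyl is delivered into the cleft between the one-carbon bridges; that isomer has trans phenyls and cannot be corrected later. The 1,4-biradical may also fall back to the diene, so that only E/Z isomerisation is seen, or the sensitiser triplet may abstract the allylic carbinol hydrogen. The fallback sets out from 2 and changes both the chromophore and the excited state. Oxidation of one allylic alcohol (DDQ, 1 equiv, dioxane, rt) should give (1E,5E)-4-hydroxy-1,6-diphenylhexa-1,5-dien-3-one F1. Direct irradiation without sensitiser (366 nm, degassed MeCN, 0.01 M) excites the enone itself, and the crossed cyclisation of 1,5-hexadien-3-ones to bicyclo[2.1.1]hexan-2-ones should give 3-hydroxy-5,6-diphenylbicyclo[2.1.1]hexan-2-one F2. Its trigonal carbonyl carbon leaves each phenyl with one neighbour on the bridge instead of two, which should ease placement of both phenyls beside the bridge. Reduction (NaBH4, MeOH, 0 °C) should give 3 together with its cis-glycol epimer, cis-5,6-diphenylbicyclo[2.1.1]hexane-2,3-diol F3, and Pb(OAc)4 cleaves both to the same dialdehyde, so the route is rejoined at 4.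

Step 3. The rigid trans-glycol (O–C–C–O torsion near 120°) cannot form a cyclic lead ester, so cleavage may be slow, and forcing it may lead to over-oxidation of the aldehydes. The fallback sets out from 3 and cleaves at the diketone oxidation level, where no cyclic ester is needed. Swern oxidation ((COCl)2, DMSO, Et3N, CH2Cl2, −78 °C) should give the non-enolisable 5,6-diphenylbicyclo[2.1.1]hexane-2,3-dione F4. Alkaline hydrogen peroxide (H2O2, NaOH, aq. MeOH, 0 °C → rt) cleaves the 1,2-diketone to all-cis-2,4-diphenylcyclobutane-1,3-dicarboxylic acid F5. Reduction (BH3·THF, 0 °C → rt) gives all-cis-[2,4-diphenylcyclobutane-1,3-diyl]dimethanol F6, and a second Swern oxidation rejoins the route at 4.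

Step 6. After the first addition, the alkoxide may add to the cis-1,3 aldehyde and mask it as a bicyclic lactolate, or the basic aryllithium may enolise the α-branched aldehyde, so that double addition stays incomplete. The fallback sets out from 5 and acylates at the carboxylic acid level. Pinnick oxidation (NaClO2, NaH2PO4, 2-methyl-2-butene, t-BuOH/H2O) should give (1α,2β,3α,4β)-2,4-diphenylcyclobutane-1,3-dicarboxylic acid F7. Amide formation (CDI, 2.5 equiv, then MeNHOMe·HCl, 3 equiv, CH2Cl2) gives the bis(N-methoxy-N-methylamide) F8. Aryllithium 8, made from 7 as in step 6 (2.5 equiv, THF, −78 °C), adds once to each Weinreb amide and gives the diketone directly, so the route is rejoined at 10 without passing through 9 or step 7.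

**Further compounds**

F1 | step 2 | (1E,5E)-4-hydroxy-1,6-diphenylhexa-1,5-dien-3-one (racemic) | O=C(/C=C/c1ccccc1)[C@@H](O)/C=C/c1ccccc1
F2 | step 2 | 3-hydroxy-5,6-diphenylbicyclo[2.1.1]hexan-2-one, both phenyls on the side of the two-carbon bridge (racemic) | O=C1[C@@H](O)[C@@H]2[C@H](c3ccccc3)[C@H]1[C@@H]2c1ccccc1
F3 | step 2 | cis-5,6-diphenylbicyclo[2.1.1]hexane-2,3-diol, both phenyls on the side of the glycol bridge | O[C@H]1[C@@H](O)[C@@H]2[C@H](c3ccccc3)[C@H]1[C@@H]2c1ccccc1
F4 | step 3 | 5,6-diphenylbicyclo[2.1.1]hexane-2,3-dione, both phenyls on the side of the dione bridge | O=C1C(=O)[C@@H]2[C@H](c3ccccc3)[C@H]1[C@@H]2c1ccccc1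
F5 | step 3 | all-cis-2,4-diphenylcyclobutane-1,3-dicarboxylic acid | O=C(O)[C@@H]1[C@H](c2ccccc2)[C@H](C(=O)O)[C@@H]1c1ccccc1
F6 | step 3 | all-cis-[2,4-diphenylcyclobutane-1,3-diyl]dimethanol | OC[C@@H]1[C@H](c2ccccc2)[C@H](CO)[C@@H]1c1ccccc1
F7 | step 6 | (1α,2β,3α,4β)-2,4-diphenylcyclobutane-1,3-dicarboxylic acid | O=C(O)[C@H]1[C@H](c2ccccc2)[C@@H](C(=O)O)[C@@H]1c1ccccc1
F8 | step 6 | (1α,2β,3α,4β)-N1,N3-dimethoxy-N1,N3-dimethyl-2,4-diphenylcyclobutane-1,3-dicarboxamide | CON(C)C(=O)[C@H]1[C@H](c2ccccc2)[C@@H](C(=O)N(C)OC)[C@@H]1c1ccccc1
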